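**Retrosynthetic overview**
1. The C40 polyene is cut at C15=C15' (Wittig): epoxy C20 aldehyde 18 plus ε-ring C20 phosphonium salt 25, the latter from resolved α-ionone by two Horner–Wadsworth–Emmons extensions.
2. The strategy rests on C9, the trisubstituted carbon of the C9=C10 alkene that carries the C8 vinyl arm to the epoxy ring and the C19 methyl. It is traced back to the CBr2 carbon of dibromotriene 13 (C9–C15), whose bromines are replaced in fixed order: first by alkenylboronate 6 (C8–C9), then by methyl from Me2Zn (C9–C19).
3. Boronate 6 comes from β-cyclocitral by Sharpless epoxidation (sets C5 and C6), alkynylation and hydroboration; 13 comes from the C5 acetoxy enal by Wittig homologation and dibromo-olefination.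
4. Ring order: both cyclohexene rings are bought; the only ring formed is the oxirane (step 2).

Key step: step 10

Remark: positions are given in carotenoid numbering (C5 and C6 are the epoxide carbons, C6' is the ε-ring stereocentre).
Remark: the Suzuki stage of step 10 needs water and the Me2Zn stage excludes it, so the two couplings are run consecutively in one flask with the volatiles stripped in between; bromide 15 is not purified.
Remark: (R)-α-ionone is obtained from the racemate by chromatography on a chiral phase.

**Epoxy-ring boronate**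

Step 1
Reactants: 1 β-cyclocitral
Product: 2 β-cyclogeraniol
Conditions: NaBH4, MeOH, 0 °C
Reagents that add atoms: none
Why: Borohydride 1,2-reduction of the hindered enal gives the primary allylic alcohol that serves as the directing handle for the epoxidation, and no stereocentre is formed.

Step 2
Reactants: 2 β-cyclogeraniol
Product: 3 [(1R,6R)-2,2,6-trimethyl-7-oxabicyclo[4.1.0]heptan-1-yl]methanol
Conditions: Ti(O-i-Pr)4 (0.3 equiv), D-(−)-diethyl tartrate [diethyl (2S,3S)-tartrate, 0.36 equiv], t-BuOOH (anhydrous, isooctane), 4 Å MS, CH2Cl2, −20 °C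
Reagents that add atoms: tert-butyl hydroperoxide CC(C)(C)OO
Why: Sharpless asymmetric epoxidation, in which the allylic hydroxyl binds the titanium–tartrate complex and the peroxide oxygen is delivered to one face of the tetrasubstituted C5=C6 bond, so that by the empirical facial rule the (S,S)-tartrate should give the (1R,6R) epoxy alcohol, whose two new cis-fused stereocentres have the spatial arrangement of the (5R,6S) end group of the target.

Step 3
Reactants: 3 epoxy alcohol
Product: 4 (1S,6R)-2,2,6-trimethyl-7-oxabicyclo[4.1.0]heptane-1-carbaldehyde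
Conditions: n-Pr4N[RuO4] (5 mol %), N-methylmorpholine N-oxide, 4 Å MS, CH2Cl2, 23 °C
Reagents that add atoms: none
Why: Ley–Griffith oxidation under neutral anhydrous conditions should convert the neopentyl-type primary alcohol into the aldehyde without opening the acid-sensitive epoxide, and the quaternary α-carbon cannot epimerise (the descriptor at C1 changes only because CHO outranks C6).

Step 4
Reactants: 4 epoxy aldehyde
Product: 5 (1R,6R)-1-ethynyl-2,2,6-trimethyl-7-oxabicyclo[4.1.0]heptane
Conditions: dimethyl (1-diazo-2-oxopropyl)phosphonate, K2CO3, MeOH, 0 → 23 °C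
Reagents that add atoms: dimethyl (1-diazo-2-oxopropyl)phosphonate CC(=O)C(=[N+]=[N-])P(=O)(OC)OC
Why: Ohira–Bestmann (Seyferth–Gilbert) homologation, in which the diazomethylphosphonate anion formed by methanolysis adds to the non-enolisable aldehyde and loss of phosphate and N2 with a 1,2-shift gives the terminal alkyne under mildly basic conditions that the epoxide tolerates.

Step 5
Reactants: 5 epoxy alkyne
Product: 6 4,4,5,5-tetramethyl-2-[(E)-2-[(1S,6R)-2,2,6-trimethyl-7-oxabicyclo[4.1.0]heptan-1-yl]ethenyl]-1,3,2-dioxaborolane
Conditions: pinacolborane (1.5 equiv), Cp2Zr(H)Cl (10 mol %), Et3N (10 mol %), neat, 60 °C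
Reagents that add atoms: pinacolborane CC1(C)OBOC1(C)C
Why: Zirconium-catalysed hydroboration, in which Cp2Zr(H)Cl adds syn to the terminal alkyne with the metal at the unhindered terminus and hands the alkenyl group to boron, so the (E)-alkenylboronate should form with anti-Markovnikov regiochemistry and without Lewis-acid opening of the epoxide.

**Dibromotriene**

Step 6
Reactants: 7 (E)-4-acetoxy-2-methylbut-2-enal
Product: 8 (2E,4E)-6-acetoxy-4-methylhexa-2,4-dienal
Conditions: Ph3P=CHCHO (1.05 equiv), toluene, 70 °C
Reagents that add atoms: (triphenylphosphoranylidene)acetaldehyde O=CC=P(c1ccccc1)(c1ccccc1)c1ccccc1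
Why: Wittig two-carbon homologation with the formyl-stabilised ylide, which is expected to give the E enal and to leave the trisubstituted alkene and the acetate untouched, the near-stoichiometric ylide limiting a second homologation.

Step 7
Reactants: 8 dienal acetate, 9 carbon tetrabromide
Product: 11 (2E,4E)-7,7-dibromo-3-methylhepta-2,4,6-trien-1-yl acetate, via dibromomethylene(triphenyl)phosphorane 10 (not isolated)
Conditions: PPh3, Zn dust, CBr4 (2 equiv each), CH2Cl2, 23 °C; then 8, 0 → 23 °C
Reagents that add atoms: none
Why: Ramirez dibromo-olefination (first stage of the Corey–Fuchs sequence), in which the ylide 10 preformed from CBr4, PPh3 and Zn condenses with the aldehyde under essentially neutral conditions to give the 1,1-dibromoalkene.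

Step 8
Reactants: 11 dibromotriene acetate
Product: 12 (2E,4E)-7,7-dibromo-3-methylhepta-2,4,6-trien-1-ol
Conditions: K2CO3 (0.2 equiv), MeOH, 0 °C
Reagents that add atoms: none
Why: Base-catalysed transesterification (Zemplén-type methanolysis) removes the allylic acetate, which would otherwise ionise with zerovalent palladium in step 10, while the gem-dibromoalkene is inert to catalytic carbonate at 0 °C.

Step 9
Reactants: 12 dibromotrienol
Product: 13 tert-butyldimethylsilyl ether of (2E,4E)-7,7-dibromo-3-methylhepta-2,4,6-trien-1-ol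
Conditions: TBSCl, imidazole, DMF, 0 → 23 °C
Reagents that add atoms: tert-butyldimethylsilyl chloride CC(C)(C)[Si](C)(C)Cl
Why: Standard silylation of the primary allylic alcohol gives an ether that is inert to zerovalent palladium, TlOEt and Me2Zn.

**Key coupling and epoxy C20 aldehyde**

Step 10
Reactants: 6 epoxy-ring (E)-alkenylboronate, 13 silylated dibromotriene, 14 dimethylzinc
Product: 16 tert-butyldimethylsilyl ether of (5R,6S)-5,6-epoxy-5,6-dihydroretinol, via (9Z)-9-bromo-19-nor silyl ether 15 (not isolated)
Conditions: Pd(PPh3)4 (5 mol %), TlOEt (1.8 equiv), THF/H2O 3:1, 25 °C; volatiles stripped in the same flask (toluene azeotrope); then Pd(P(t-Bu)3)2 (10 mol %), Me2Zn (4 equiv), THF, 0 → 25 °C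
Reagents that add atoms: none
Why: Zerovalent palladium from Pd(PPh3)4 inserts preferentially into the C9–Br bond trans to the C10–C11 dienyl arm of 13, the less hindered of the two, and the TlOEt-activated boronate 6 transmetallates with retention of its E geometry, so reductive elimination forms C8–C9 and leaves the (9Z)-bromide 15 (a Suzuki–Miyaura monoalkenylation of a 1,1-dibromoalkene). The second cycle, with Pd(P(t-Bu)3)2 and Me2Zn 14, is a Negishi methylation in which oxidative addition, zinc-to-palladium methyl transfer and reductive elimination all proceed with retention, forming C9–C19 and hence the 9E trisubstituted alkene. The closest known reaction type is the trans-selective monoalkenylation of 1,1-dibromoalkenes followed by stereoretentive methylation with methylzinc reagents. No ring is closed and no stereocentre is created, the (5R,6S) epoxide and the 7E alkene being carried in unchanged by 6. The step needs site selectivity between the two bromines, secured by the steric difference between the positions cis and trans to C11 and by only a slight excess of 6 at 25 °C, and it needs geometric fidelity in the methylation, secured by the bulky electron-rich P(t-Bu)3 ligand, which makes reductive elimination outrun the isomerisation of the 2-palladadiene that other ligands allow. Mild base and the absence of Brønsted acid should keep the vinyl epoxide and the silyl ether intact.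

Step 11
Reactants: 16 silyl ether of epoxyretinol
Product: 17 (5R,6S)-5,6-epoxy-5,6-dihydroretinol
Conditions: Bu4NF, THF, 0 °C
Reagents that add atoms: none
Why: Fluoride-mediated desilylation under non-acidic conditions should free the primary allylic alcohol and leave the epoxide and the tetraene intact.

Step 12
Reactants: 17 epoxyretinol
Product: 18 (5R,6S)-5,6-epoxy-5,6-dihydroretinal
Conditions: activated MnO2 (excess), Na2CO3, CH2Cl2, 23 °C, dark
Reagents that add atoms: none
Why: Selective MnO2 oxidation of the allylic alcohol to the polyenal is a neutral heterogeneous oxidation that touches neither the epoxide nor the E alkenes.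

**ε-Ring C20 phosphonium salt**

Step 13
Reactants: 19 racemic α-ionone
Product: 20 (R)-α-ionone
Conditions: preparative chromatography on amylose tris(3,5-dimethylphenylcarbamate)/silica, heptane/i-PrOH, 23 °C
Reagents that add atoms: none
Why: Resolution of the racemate by chromatography on a chiral stationary phase is a purely physical separation that cannot epimerise C6, the dextrorotatory fraction being the (R)-enantiomer.

Step 14
Reactants: 20 (R)-α-ionone
Product: 21 (2E,4E)-3-methyl-5-[(1R)-2,6,6-trimethylcyclohex-2-en-1-yl]penta-2,4-dienenitrile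
Conditions: (EtO)2P(O)CH2CN, NaH (slight deficit, anion preformed), THF, 0 → 23 °C; 9Z isomer removed on silica
Reagents that add atoms: diethyl (cyanomethyl)phosphonate CCOP(=O)(CC#N)OCC
Why: Horner–Wadsworth–Emmons olefination of the methyl ketone with the preformed phosphonate anion should favour the 9E nitrile, and the anion is too weakly basic to deprotonate the C6 stereocentre or to move the ring alkene into conjugation.

Step 15
Reactants: 21 C15 nitrile
Product: 22 (2E,4E)-3-methyl-5-[(1R)-2,6,6-trimethylcyclohex-2-en-1-yl]penta-2,4-dienal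
Conditions: i-Bu2AlH, toluene, −78 °C; aqueous sodium potassium tartrate work-up
Reagents that add atoms: water O
Why: Partial reduction of the nitrile with i-Bu2AlH stops at the N-aluminated aldimine, which is hydrolysed on buffered aqueous work-up to the C15 aldehyde.

Step 16
Reactants: 22 C15 aldehyde
Product: 23 ethyl (6R)-α-retinoate
Conditions: triethyl 3-methyl-4-phosphonocrotonate, n-BuLi, DMPU, THF, −78 → 0 °C
Reagents that add atoms: triethyl (E)-3-methyl-4-phosphonobut-2-enoate CCOC(=O)/C=C(C)/CP(=O)(OCC)OCC
Why: Vinylogous Horner–Wadsworth–Emmons reaction of the γ-lithiated C5 phosphonate with the dienal is expected to form the 11E alkene and mainly the 13E ester, any 13Z isomer being removed by chromatography.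

Step 17
Reactants: 23 ethyl α-retinoate
Product: 24 (6R)-α-retinol
Conditions: i-Bu2AlH (2.2 equiv), THF, −78 °C
Reagents that add atoms: none
Why: 1,2-Reduction of the conjugated ester with i-Bu2AlH gives the allylic alcohol without touching the polyene or the stereocentre.

Step 18
Reactants: 24 α-retinol
Product: 25 (6R)-α-retinyltriphenylphosphonium bromide
Conditions: Ph3P·HBr, MeOH, 0 → 23 °C, dark
Reagents that add atoms: triphenylphosphine hydrobromide [Br-].c1ccc(cc1)[PH+](c1ccccc1)c1ccccc1
Why: SN1-type phosphonium salt formation, in which the weak acid Ph3PH+ ionises the polyenylic alcohol and PPh3 traps the delocalised cation at terminal C15, the site that keeps the tetraene conjugated.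

**Final coupling**

Step 19
Reactants: 25 α-retinyltriphenylphosphonium bromide, 18 epoxy C20 aldehyde
Product: 28 (5R,6S,6'R)-5,6-epoxy-5,6-dihydro-β,ε-carotene (target), via α-retinylidene(triphenyl)phosphorane 26 (not isolated), via (15Z)-isomer of the target 27 (not isolated)
Conditions: NaOMe, MeOH/CH2Cl2, 0 → 23 °C, dark, Ar; then n-heptane, reflux, Ar; crystallisation
Reagents that add atoms: none
Why: Wittig olefination, in which NaOMe converts 25 into the polyenyl ylide 26 that condenses with aldehyde 18 to form C15=C15' as an E/Z mixture, and the thermally labile central Z isomer 27 should revert to the all-E polyene on heating in a hydrocarbon, base and heat leaving the epoxide (C5, C6) and the C6' stereocentre untouched.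

**Compound list**
1 | β-cyclocitral | CC1=C(C=O)C(C)(C)CCC1 | starting material
2 | β-cyclogeraniol | CC1=C(CO)C(C)(C)CCC1 | intermediate
3 | [(1R,6R)-2,2,6-trimethyl-7-oxabicyclo[4.1.0]heptan-1-yl]methanol | OC[C@@]12O[C@]1(C)CCCC2(C)C | intermediate
4 | (1S,6R)-2,2,6-trimethyl-7-oxabicyclo[4.1.0]heptane-1-carbaldehyde | O=C[C@@]12O[C@]1(C)CCCC2(C)C | intermediate
5 | (1R,6R)-1-ethynyl-2,2,6-trimethyl-7-oxabicyclo[4.1.0]heptane | C#C[C@@]12O[C@]1(C)CCCC2(C)C | intermediate
6 | 4,4,5,5-tetramethyl-2-[(E)-2-[(1S,6R)-2,2,6-trimethyl-7-oxabicyclo[4.1.0]heptan-1-yl]ethenyl]-1,3,2-dioxaborolane | CC1(C)OB(OC1(C)C)/C=C/[C@@]23O[C@]2(C)CCCC3(C)C | intermediate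
7 | (E)-4-acetoxy-2-methylbut-2-enal | CC(=O)OC/C=C(C)/C=O | starting material
8 | (2E,4E)-6-acetoxy-4-methylhexa-2,4-dienal | CC(=O)OC/C=C(C)/C=C/C=O | intermediate
9 | carbon tetrabromide | BrC(Br)(Br)Br | starting material
10 | (dibromomethylene)triphenylphosphorane | BrC(Br)=P(c1ccccc1)(c1ccccc1)c1ccccc1 | intermediate (not isolated)
11 | (2E,4E)-7,7-dibromo-3-methylhepta-2,4,6-trien-1-yl acetate | CC(=O)OC/C=C(C)/C=C/C=C(Br)Br | intermediate
12 | (2E,4E)-7,7-dibromo-3-methylhepta-2,4,6-trien-1-ol | OC/C=C(C)/C=C/C=C(Br)Br | intermediate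
13 | tert-butyldimethylsilyl ether of (2E,4E)-7,7-dibromo-3-methylhepta-2,4,6-trien-1-ol | BrC(Br)=C/C=C/C(C)=C/CO[Si](C)(C)C(C)(C)C | intermediate
14 | dimethylzinc | C[Zn]C | starting material
15 | tert-butyldimethylsilyl ether of (5R,6S,9Z)-9-bromo-5,6-epoxy-5,6-dihydro-19-norretinol | CC(C)(C)[Si](C)(C)OC/C=C(C)/C=C/C=C(Br)/C=C/[C@@]12O[C@]1(C)CCCC2(C)C | intermediate (not isolated)
16 | tert-butyldimethylsilyl ether of (5R,6S)-5,6-epoxy-5,6-dihydroretinol | CC(C)(C)[Si](C)(C)OC/C=C(C)/C=C/C=C(C)/C=C/[C@@]12O[C@]1(C)CCCC2(C)C | intermediate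
17 | (5R,6S)-5,6-epoxy-5,6-dihydroretinol | OC/C=C(C)/C=C/C=C(C)/C=C/[C@@]12O[C@]1(C)CCCC2(C)C | intermediate
18 | (5R,6S)-5,6-epoxy-5,6-dihydroretinal | O=C/C=C(C)/C=C/C=C(C)/C=C/[C@@]12O[C@]1(C)CCCC2(C)C | intermediate
19 | racemic α-ionone | CC1=CCCC(C)(C)C1/C=C/C(C)=O | starting material
20 | (R)-α-ionone | CC1=CCCC(C)(C)[C@H]1/C=C/C(C)=O | intermediate
21 | (2E,4E)-3-methyl-5-[(1R)-2,6,6-trimethylcyclohex-2-en-1-yl]penta-2,4-dienenitrile | CC1=CCCC(C)(C)[C@H]1/C=C/C(C)=C/C#N | intermediate
22 | (2E,4E)-3-methyl-5-[(1R)-2,6,6-trimethylcyclohex-2-en-1-yl]penta-2,4-dienal | CC1=CCCC(C)(C)[C@H]1/C=C/C(C)=C/C=O | intermediate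
23 | ethyl (6R)-α-retinoate | CC1=CCCC(C)(C)[C@H]1/C=C/C(C)=C/C=C/C(C)=C/C(=O)OCC | intermediate
24 | (6R)-α-retinol | CC1=CCCC(C)(C)[C@H]1/C=C/C(C)=C/C=C/C(C)=C/CO | intermediate
25 | (6R)-α-retinyltriphenylphosphonium bromide | CC1=CCCC(C)(C)[C@H]1/C=C/C(C)=C/C=C/C(C)=C/C[P+](c1ccccc1)(c1ccccc1)c1ccccc1.[Br-] | intermediate
26 | (6R)-α-retinylidene(triphenyl)phosphorane | CC1=CCCC(C)(C)[C@H]1/C=C/C(C)=C/C=C/C(C)=C/C=P(c1ccccc1)(c1ccccc1)c1ccccc1 | intermediate (not isolated)
27 | (5R,6S,6'R,15Z)-5,6-epoxy-5,6-dihydro-β,ε-carotene | CC1=CCCC(C)(C)[C@H]1/C=C/C(C)=C/C=C/C(C)=C/C=C\C=C(C)\C=C\C=C(C)\C=C\[C@@]12O[C@]1(C)CCCC2(C)C | intermediate (not isolated)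
28 | (5R,6S,6'R)-5,6-epoxy-5,6-dihydro-β,ε-carotene | CC1=CCCC(C)(C)[C@H]1/C=C/C(C)=C/C=C/C(C)=C/C=C/C=C(C)/C=C/C=C(C)/C=C/[C@@]12O[C@]1(C)CCCC2(C)C | target

**Totals**
Total step count: 19. Longest linear sequence: 9 steps (steps 1–5, 10–12, 19, from β-cyclocitral).

**Steps most likely to fail**

1. Step 10. What may go wrong: oxidative addition at both C–Br bonds (double alkenylation), scrambling of the C9 geometry during the methylation, or opening of the vinyl epoxide by the zinc halide that builds up. Fallback (olefination in place of cross-coupling; sets out from 4, returns at 17): Wittig reaction of 4 with 1-(triphenylphosphoranylidene)propan-2-one in refluxing toluene should give (5R,6S)-5,6-epoxy-5,6-dihydro-β-ionone F1. Horner–Wadsworth–Emmons reaction with diethyl (cyanomethyl)phosphonate/NaH then gives the epoxy C15 nitrile F2, and i-Bu2AlH at −78 °C with buffered hydrolysis gives the epoxy C15 aldehyde F3. A second Horner–Wadsworth–Emmons reaction with lithiated triethyl 3-methyl-4-phosphonocrotonate gives ethyl (5R,6S)-5,6-epoxy-5,6-dihydroretinoate F4, and i-Bu2AlH reduction delivers 17, from which step 12 follows.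

2. Step 2. What may go wrong: insufficient enantiofacial discrimination on the hindered tetrasubstituted alkene, or induction in the opposite sense; the configuration of 3 would be checked chiroptically before going on, and the enantiomeric tartrate is the direct remedy for a wrong sense. Fallback (racemic epoxidation and resolution; sets out from 2, returns at 3): m-CPBA, NaHCO3, CH2Cl2, 0 °C should give the racemic cis-fused epoxy alcohol F5, and its enantiomers are separated by preparative chromatography on a chiral stationary phase to supply 3.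

3. Step 18. What may go wrong: under the acidic ionisation, proton loss from C6' of the polyenyl cation (retro rearrangement with migration of the double bonds and erosion of the stereocentre) competes with capture by PPh3. Fallback (sulfone olefination under non-acidic conditions; sets out from 24, returns at 28): Mitsunobu thioetherification of 24 with 2-mercaptobenzothiazole (PPh3, diisopropyl azodicarboxylate) gives the benzothiazolyl sulfide F6. Oxidation with H2O2 and catalytic (NH4)6Mo7O24 gives the benzothiazolyl sulfone F7. Julia–Kocienski olefination of aldehyde 18 with F7 (NaN(SiMe3)2, THF, −78 °C), followed by the thermal equilibration of step 19, ends at 28.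

**Further compounds**
F1 | step 10 | (E)-4-[(1S,6R)-2,2,6-trimethyl-7-oxabicyclo[4.1.0]heptan-1-yl]but-3-en-2-one | CC(=O)/C=C/[C@@]12O[C@]1(C)CCCC2(C)C
F2 | step 10 | (2E,4E)-3-methyl-5-[(1S,6R)-2,2,6-trimethyl-7-oxabicyclo[4.1.0]heptan-1-yl]penta-2,4-dienenitrile | N#C/C=C(C)/C=C/[C@@]12O[C@]1(C)CCCC2(C)C
F3 | step 10 | (2E,4E)-3-methyl-5-[(1S,6R)-2,2,6-trimethyl-7-oxabicyclo[4.1.0]heptan-1-yl]penta-2,4-dienal | O=C/C=C(C)/C=C/[C@@]12O[C@]1(C)CCCC2(C)C
F4 | step 10 | ethyl (5R,6S)-5,6-epoxy-5,6-dihydroretinoate | CCOC(=O)/C=C(C)/C=C/C=C(C)/C=C/[C@@]12O[C@]1(C)CCCC2(C)C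
F5 | step 2 | racemic (2,2,6-trimethyl-7-oxabicyclo[4.1.0]heptan-1-yl)methanol | OCC12OC1(C)CCCC2(C)C
F6 | step 18 | 2-[(6R)-α-retinylsulfanyl]-1,3-benzothiazole | CC1=CCCC(C)(C)[C@H]1/C=C/C(C)=C/C=C/C(C)=C/CSc1nc2ccccc2s1
F7 | step 18 | 2-[(6R)-α-retinylsulfonyl]-1,3-benzothiazole | CC1=CCCC(C)(C)[C@H]1/C=C/C(C)=C/C=C/C(C)=C/CS(=O)(=O)c1nc2ccccc2s1
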